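**Retrosynthetic overview**
1. Target 29 ⇐ tris-silyl ether 28 (desilylation) ⇐ α-diazo ester 25: Rh carbenoid → bicyclic oxonium ylide → ring-expanding Stevens [1,2]-shift, which forms C1–C2 and turns the oxane into the oxepane.
2. 25 ⇐ acid 19 + tertiary alkoxide from pyranone 13 and MeLi (ester C7–O6), then ring-alkene saturation and diazo transfer.
3. 13 ⇐ (S)-furyl carbinol 11 by Achmatowicz ring expansion; 11 ⇐ furan + 3-chloropropanoyl chloride + (Z)-vinyl iodide from but-2-yn-1-ol (conjugate addition, asymmetric transfer hydrogenation).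
4. 19 ⇐ Z-selective Wittig of the ylide from 5-bromopentanoic acid with silylated hydroxyacetone.
5. Ring order: furan → 2H-pyran-3-one/oxane (step 6) → oxepane, 1,4-dioxan-2-one and ε-lactone of the bicyclo[3.2.2] core together (step 14).

Assumption: TBS = tert-butyldimethylsilyl; C1, C2, C5, C7, C9, O6, O8 are the 6,8-dioxabicyclo[3.2.2]nonan-7-one locants of the target; the Rh2L4 unit of the carbenoid is written [Rh] in its SMILES; anomeric mixtures carry no descriptor at the anomeric carbon.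

**Step 1**
Reactants: 1 but-2-yn-1-ol
Product: 3 (Z)-3-iodobut-2-en-1-ol, via cyclic (Z)-vinylalanate 2 (not isolated)
Conditions: Red-Al, THF, 0 °C → rt; then I2, −78 → 0 °C
Reagents that add atoms: iodine, II
Why: Alkoxide-directed trans-hydroalumination puts Al on C3 cis to CH2O in a five-membered alanate, and iodinolysis with retention gives only the (Z)-iodide.

**Step 2**
Reactants: 3 (Z)-3-iodobut-2-en-1-ol
Product: 4 (Z)-tert-butyl[(3-iodobut-2-en-1-yl)oxy]dimethylsilane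
Conditions: TBSCl, imidazole, CH2Cl2, 0 °C → rt
Reagents that add atoms: tert-butyldimethylsilyl chloride, CC(C)(C)[Si](C)(C)Cl
Why: Routine silylation of a primary alcohol; the silyl ether survives the organometallic steps and leaves in the final global deprotection.

**Step 3**
Reactants: 5 furan; 6 3-chloropropanoyl chloride
Product: 7 3-chloro-1-(furan-2-yl)propan-1-one
Conditions: SnCl4 (1.0 equiv), CH2Cl2, −78 → −40 °C
Reagents that add atoms: none
Why: Friedel–Crafts acylation of furan is α-selective, and a mild Lewis acid at low temperature avoids furan polymerisation.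

**Step 4**
Reactants: 4 (Z)-tert-butyl[(3-iodobut-2-en-1-yl)oxy]dimethylsilane; 7 3-chloro-1-(furan-2-yl)propan-1-one
Product: 10 (4Z)-6-(TBSO)-1-(furan-2-yl)-4-methylhex-4-en-1-one, via (Z)-alkenylmagnesium chloride 8 (not isolated), via furyl vinyl ketone 9 (not isolated)
Conditions: 4, i-PrMgCl·LiCl, THF, 0 °C → rt; 7, Et3N, THF, 0 °C, filtered; combined with CuI·2LiCl (20 mol %), −40 °C; aq NH4Cl
Reagents that add atoms: none
Why: Oxygen-assisted I/Mg exchange keeps the Z geometry (and avoids the silyl migration of the lithium analogue), and copper-catalysed conjugate addition to the vinyl ketone released by HCl elimination forms the chain with the (Z)-alkene intact.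

**Step 5**
Reactants: 10 (4Z)-6-(TBSO)-1-(furan-2-yl)-4-methylhex-4-en-1-one
Product: 11 (1S,4Z)-6-(TBSO)-1-(furan-2-yl)-4-methylhex-4-en-1-ol
Conditions: RuCl[(S,S)-TsDPEN](p-cymene) (1 mol %), HCO2H/Et3N 5:2, CH2Cl2, rt
Reagents that add atoms: none
Why: Noyori asymmetric transfer hydrogenation of a 2-furyl alkyl ketone with the (S,S)-catalyst gives the (S)-carbinol in high ee, which sets C9 of the target.

**Step 6**
Reactants: 11 (1S,4Z)-6-(TBSO)-1-(furan-2-yl)-4-methylhex-4-en-1-ol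
Product: 12 (2S)-6-hydroxy-2-[(3Z)-5-(TBSO)-3-methylpent-3-en-1-yl]-2H-pyran-3(6H)-one (anomeric mixture)
Conditions: NBS (1.05 equiv), NaHCO3, NaOAc, THF/H2O 4:1, 0 °C
Reagents that add atoms: water, O
Why: Achmatowicz oxidative ring expansion; the furan is far more electron-rich than the trisubstituted alkene bearing an allylic silyloxy group, so one equivalent of NBS at 0 °C reacts at the furan, and C9 is untouched.

**Step 7**
Reactants: 12 (2S)-6-hydroxy-2-[(3Z)-5-(TBSO)-3-methylpent-3-en-1-yl]-2H-pyran-3(6H)-one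
Product: 13 (2S,6S)-6-(TBSO)-2-[(3Z)-5-(TBSO)-3-methylpent-3-en-1-yl]-2H-pyran-3(6H)-one (2,6-trans)
Conditions: TBSCl, imidazole, CH2Cl2, −20 → 0 °C; chromatography
Reagents that add atoms: tert-butyldimethylsilyl chloride, CC(C)(C)[Si](C)(C)Cl
Why: Silylation of the equilibrating lactol gives mainly the 2,6-trans silyl acetal (pseudo-axial anomeric OTBS, anomeric effect), which fixes the future C2 configuration; the minor cis anomer is removed.

**Step 8**
Reactants: 14 5-bromopentanoic acid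
Product: 15 (4-carboxybutyl)triphenylphosphonium bromide
Conditions: PPh3, MeCN, reflux
Reagents that add atoms: triphenylphosphine, c1ccc(cc1)P(c1ccccc1)c1ccccc1
Why: SN2 quaternisation of a primary bromide by PPh3.

**Step 9**
Reactants: 16 hydroxyacetone
Product: 17 1-(TBSO)propan-2-one
Conditions: TBSCl, imidazole, CH2Cl2, 0 °C
Reagents that add atoms: tert-butyldimethylsilyl chloride, CC(C)(C)[Si](C)(C)Cl
Why: Routine silylation, which supplies the α-silyloxy ketone needed for a Z-selective Wittig reaction.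

**Step 10**
Reactants: 15 (4-carboxybutyl)triphenylphosphonium bromide; 17 1-(TBSO)propan-2-one
Product: 19 (5Z)-7-(TBSO)-6-methylhept-5-enoic acid, via carboxylate ylide 18 (not isolated)
Conditions: NaHMDS (2.1 equiv), THF, 0 °C; then 17, −78 °C → rt; aq HCl to pH 4
Reagents that add atoms: none
Why: Wittig reaction of a salt-free non-stabilised ylide with an α-alkoxy ketone is strongly Z-selective (chain cis to CH2OSi), which gives the (Z)-2-methyl-allylic ether end.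

**Step 11**
Reactants: 13 (2S,6S)-6-(TBSO)-2-[(3Z)-5-(TBSO)-3-methylpent-3-en-1-yl]-2H-pyran-3(6H)-one; 19 (5Z)-7-(TBSO)-6-methylhept-5-enoic acid
Product: 22 (2S,3R,6S)-6-(TBSO)-2-[(3Z)-5-(TBSO)-3-methylpent-3-en-1-yl]-3-methyl-3,6-dihydro-2H-pyran-3-yl (5Z)-7-(TBSO)-6-methylhept-5-enoate, via lithium alkoxide 20 (not isolated), via acid chloride 21 (not isolated)
Conditions: 13, MeLi (1.05 equiv), THF, −78 °C; 19, 1-chloro-N,N,2-trimethylprop-1-en-1-amine, CH2Cl2, 0 °C → rt; then 21 added to 20, −78 → 0 °C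
Reagents that add atoms: methyllithium, C[Li]
Why: 1,2-Addition of MeLi to the enone occurs anti to the pseudo-axial anomeric OTBS (methyl cis to the C9 chain, which sets C5 as R), and the hindered lithium tertiary alkoxide is acylated in the same flask by the neutral-generated acid chloride.

**Step 12**
Reactants: 22 the dihydropyranyl ester of step 11
Product: 23 (2S,3R,6S)-6-(TBSO)-2-[(3Z)-5-(TBSO)-3-methylpent-3-en-1-yl]-3-methyloxan-3-yl (5Z)-7-(TBSO)-6-methylhept-5-enoate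
Conditions: 2-nitrobenzenesulfonylhydrazide (NBSH), Et3N, CH2Cl2, rt
Reagents that add atoms: none
Why: Diimide reduces the cis-disubstituted ring alkene much faster than the two trisubstituted side-chain alkenes and does not cleave allylic C–O bonds.

**Step 13**
Reactants: 23 the oxanyl ester of step 12
Product: 25 (2S,3R,6S)-6-(TBSO)-2-[(3Z)-5-(TBSO)-3-methylpent-3-en-1-yl]-3-methyloxan-3-yl (5Z)-7-(TBSO)-2-diazo-6-methylhept-5-enoate, via trifluoroacetyl ester 24 (not isolated)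
Conditions: LDA, THF, −78 °C; CF3CO2CH2CF3; aq NH4Cl; then MsN3, Et3N, H2O (1 equiv), MeCN, rt
Reagents that add atoms: methanesulfonyl azide, CS(=O)(=O)N=[N+]=[N-]
Why: Detrifluoroacetylative (Regitz-type) diazo transfer: the ester enolate is activated as its α-trifluoroacetyl derivative, which takes up the diazo group and loses the trifluoroacetyl group as the N-acyl sulfonamide.

**Step 14**
Reactants: 25 the α-diazo ester of step 13
Product: 28 (1R,2S,5R,9S)-2-(TBSO)-1-[(3Z)-5-(TBSO)-4-methylpent-3-en-1-yl]-9-[(3Z)-5-(TBSO)-3-methylpent-3-en-1-yl]-5-methyl-6,8-dioxabicyclo[3.2.2]nonan-7-one, via rhodium carbenoid 26 (not isolated), via oxonium ylide 27 (not isolated)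
Conditions: Rh2(O2CCPh3)4 (2 mol %), CH2Cl2 (0.01 M), slow addition of 25, −40 → 0 °C
Reagents that add atoms: none
Why: Proposed new method: the bulky triphenylacetate ligands slow the 1,2-hydride shift of the α-alkyl carbenoid 26, whose axial ester arm (ring-flipped chair) holds the carbenoid carbon over the ring oxygen, so the six-membered bicyclo[3.3.1] oxonium ylide 27 should form ahead of the eight-membered ylide at the silyloxy oxygen; in 27 the O–C bond to the silyloxy-stabilised anomeric carbon is the weakest, so that carbon (not C9) should migrate to the ylide carbon and recombine in the cage on the face that held oxygen (retention gives C2 as S), forming C1–C2, expanding the oxane to the oxepane and closing the bicycle, with C1 fixed as R by the lactone bridge; the closest known reaction type is the Rh- or Cu-catalysed oxonium-ylide formation/Stevens [1,2]-shift ring expansion of cyclic acetals tethered to diazoketones, not yet shown for an α-alkyl-α-diazo ester with β-hydrogens, an O-silyl lactol as migrating terminus or a bridged-lactone product.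

**Step 15**
Reactants: 28 the tris-silyl bicyclic lactone of step 14
Product: 29 (1R,2S,5R,9S)-2-hydroxy-1-[(3Z)-5-hydroxy-4-methylpent-3-en-1-yl]-9-[(3Z)-5-hydroxy-3-methylpent-3-en-1-yl]-5-methyl-6,8-dioxabicyclo[3.2.2]nonan-7-one (CNP0105745.1)
Conditions: HF·pyridine, pyridine, THF, 0 °C → rt
Reagents that add atoms: none
Why: Buffered acidic fluoride removes all three silyl ethers without opening the lactone and without the retro-aldol cleavage of the β-hydroxy lactone that basic fluoride could cause.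

**Compound list**
1 | but-2-yn-1-ol | CC#CCO | starting material
2 | sodium 2,2-bis(2-methoxyethoxy)-3-methyl-2,5-dihydro-1,2-oxaaluminol-2-uide (cyclic (Z)-vinylalanate) | CC1=CCO[Al-]1(OCCOC)OCCOC.[Na+] | intermediate
3 | (Z)-3-iodobut-2-en-1-ol | C/C(I)=C/CO | intermediate
4 | (Z)-tert-butyl[(3-iodobut-2-en-1-yl)oxy]dimethylsilane | C/C(I)=C/CO[Si](C)(C)C(C)(C)C | intermediate
5 | furan | c1ccoc1 | starting material
6 | 3-chloropropanoyl chloride | ClCCC(Cl)=O | starting material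
7 | 3-chloro-1-(furan-2-yl)propan-1-one | ClCCC(=O)c1ccco1 | intermediate
8 | (Z)-[4-(TBSO)but-2-en-2-yl]magnesium chloride | C/C([Mg]Cl)=C/CO[Si](C)(C)C(C)(C)C | intermediate
9 | 1-(furan-2-yl)prop-2-en-1-one | C=CC(=O)c1ccco1 | intermediate
10 | (4Z)-6-(TBSO)-1-(furan-2-yl)-4-methylhex-4-en-1-one | O=C(CC/C(C)=C\CO[Si](C)(C)C(C)(C)C)c1ccco1 | intermediate
11 | (1S,4Z)-6-(TBSO)-1-(furan-2-yl)-4-methylhex-4-en-1-ol | O[C@@H](CC/C(C)=C\CO[Si](C)(C)C(C)(C)C)c1ccco1 | intermediate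
12 | (2S)-6-hydroxy-2-[(3Z)-5-(TBSO)-3-methylpent-3-en-1-yl]-2H-pyran-3(6H)-one, anomeric mixture | OC1C=CC(=O)[C@H](CC/C(C)=C\CO[Si](C)(C)C(C)(C)C)O1 | intermediate
13 | (2S,6S)-6-(TBSO)-2-[(3Z)-5-(TBSO)-3-methylpent-3-en-1-yl]-2H-pyran-3(6H)-one | CC(C)(C)[Si](C)(C)O[C@H]1C=CC(=O)[C@H](CC/C(C)=C\CO[Si](C)(C)C(C)(C)C)O1 | intermediate
14 | 5-bromopentanoic acid | OC(=O)CCCCBr | starting material
15 | (4-carboxybutyl)triphenylphosphonium bromide | OC(=O)CCCC[P+](c1ccccc1)(c1ccccc1)c1ccccc1.[Br-] | intermediate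
16 | hydroxyacetone (1-hydroxypropan-2-one) | CC(=O)CO | starting material
17 | 1-(TBSO)propan-2-one | CC(=O)CO[Si](C)(C)C(C)(C)C | intermediate
18 | sodium 5-(triphenyl-λ5-phosphanylidene)pentanoate (carboxylate ylide) | [Na+].[O-]C(=O)CCCC=P(c1ccccc1)(c1ccccc1)c1ccccc1 | intermediate
19 | (5Z)-7-(TBSO)-6-methylhept-5-enoic acid | OC(=O)CCC/C=C(/C)CO[Si](C)(C)C(C)(C)C | intermediate
20 | lithium (2S,3R,6S)-6-(TBSO)-2-[(3Z)-5-(TBSO)-3-methylpent-3-en-1-yl]-3-methyl-3,6-dihydro-2H-pyran-3-olate | CC(C)(C)[Si](C)(C)O[C@H]1C=C[C@@](C)([O-])[C@H](CC/C(C)=C\CO[Si](C)(C)C(C)(C)C)O1.[Li+] | intermediate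
21 | (5Z)-7-(TBSO)-6-methylhept-5-enoyl chloride | ClC(=O)CCC/C=C(/C)CO[Si](C)(C)C(C)(C)C | intermediate
22 | (2S,3R,6S)-6-(TBSO)-2-[(3Z)-5-(TBSO)-3-methylpent-3-en-1-yl]-3-methyl-3,6-dihydro-2H-pyran-3-yl (5Z)-7-(TBSO)-6-methylhept-5-enoate | CC(C)(C)[Si](C)(C)O[C@H]1C=C[C@@](C)(OC(=O)CCC/C=C(/C)CO[Si](C)(C)C(C)(C)C)[C@H](CC/C(C)=C\CO[Si](C)(C)C(C)(C)C)O1 | intermediate
23 | (2S,3R,6S)-6-(TBSO)-2-[(3Z)-5-(TBSO)-3-methylpent-3-en-1-yl]-3-methyloxan-3-yl (5Z)-7-(TBSO)-6-methylhept-5-enoate | CC(C)(C)[Si](C)(C)O[C@H]1CC[C@@](C)(OC(=O)CCC/C=C(/C)CO[Si](C)(C)C(C)(C)C)[C@H](CC/C(C)=C\CO[Si](C)(C)C(C)(C)C)O1 | intermediate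
24 | same oxan-3-yl ester of (5Z)-7-(TBSO)-6-methyl-2-(trifluoroacetyl)hept-5-enoic acid (α-epimers) | CC(C)(C)[Si](C)(C)O[C@H]1CC[C@@](C)(OC(=O)C(CC/C=C(/C)CO[Si](C)(C)C(C)(C)C)C(=O)C(F)(F)F)[C@H](CC/C(C)=C\CO[Si](C)(C)C(C)(C)C)O1 | intermediate
25 | (2S,3R,6S)-6-(TBSO)-2-[(3Z)-5-(TBSO)-3-methylpent-3-en-1-yl]-3-methyloxan-3-yl (5Z)-7-(TBSO)-2-diazo-6-methylhept-5-enoate | CC(C)(C)[Si](C)(C)O[C@H]1CC[C@@](C)(OC(=O)C(=[N+]=[N-])CC/C=C(/C)CO[Si](C)(C)C(C)(C)C)[C@H](CC/C(C)=C\CO[Si](C)(C)C(C)(C)C)O1 | intermediate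
26 | rhodium carbenoid of 25 | CC(C)(C)[Si](C)(C)O[C@H]1CC[C@@](C)(OC(=O)C(=[Rh])CC/C=C(/C)CO[Si](C)(C)C(C)(C)C)[C@H](CC/C(C)=C\CO[Si](C)(C)C(C)(C)C)O1 | intermediate
27 | bicyclic oxonium ylide (ring oxygen bonded to the ylide carbon) | CC(C)(C)[Si](C)(C)OC/C(C)=C\CC[C-]1C(=O)O[C@]2(C)CC[C@H](O[Si](C)(C)C(C)(C)C)[O+]1[C@H]2CC/C(C)=C\CO[Si](C)(C)C(C)(C)C | intermediate
28 | (1R,2S,5R,9S)-2-(TBSO)-1-[(3Z)-5-(TBSO)-4-methylpent-3-en-1-yl]-9-[(3Z)-5-(TBSO)-3-methylpent-3-en-1-yl]-5-methyl-6,8-dioxabicyclo[3.2.2]nonan-7-one | C/C(=C/CC[C@@]12O[C@@H](CC/C(C)=C\CO[Si](C)(C)C(C)(C)C)[C@@](C)(CC[C@@H]1O[Si](C)(C)C(C)(C)C)OC2=O)CO[Si](C)(C)C(C)(C)C | intermediate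
29 | (1R,2S,5R,9S)-2-hydroxy-1-[(3Z)-5-hydroxy-4-methylpent-3-en-1-yl]-9-[(3Z)-5-hydroxy-3-methylpent-3-en-1-yl]-5-methyl-6,8-dioxabicyclo[3.2.2]nonan-7-one | C/C(=C/CC[C@@]12O[C@@H](CC/C(C)=C\CO)[C@@](C)(CC[C@@H]1O)OC2=O)CO | target

**Totals**
Total steps: 15. Longest linear sequence: 11 (steps 1, 2, 4, 5, 6, 7, 11, 12, 13, 14, 15).

**Three steps most likely to fail**

Step 14 (the proposed new step). The risks are the 1,2-hydride shift of the carbenoid to the (Z)-enoate, C–H insertion next to the ester oxygen, and erosion of configuration at C2 during the shift. The fallback uses known chemistry (carbenoid O–H insertion, then intramolecular aldol addition); it sets out from 25 and comes back to the route at 29. Buffered fluoride (TBAF/AcOH 1:1, THF, −20 °C) removes only the anomeric silyl group and gives the lactol F1. NaBH4 (EtOH, 0 °C) reduces this through its hydroxy-aldehyde form to the diol F2. Rh2(OAc)4 (CH2Cl2, rt) then inserts the carbenoid into the secondary O–H (six-membered ring) and gives the 1,4-dioxan-2-one alcohol F3. Dess–Martin periodinane gives the aldehyde F4. LiHMDS (THF, −78 °C) closes the oxepane by aldol addition of the lactone enolate to the aldehyde and gives the bis-silyl hydroxy lactone F5, which is desilylated under the conditions of step 15 to 29.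

Step 13. The risk is incomplete enolisation or trifluoroacetylation of the hindered tertiary-alkyl ester. The fallback sets out from 23 and comes back at 25. Electrophilic azidation of the potassium enolate (KHMDS, 2,4,6-triisopropylbenzenesulfonyl azide, THF, −78 °C, AcOH quench) gives the α-azido ester F6. Staudinger reduction (PMe3, THF/H2O) gives the α-amino ester F7. Diazotisation (isoamyl nitrite, cat. AcOH, CHCl3, 60 °C) gives 25.

Step 11. The risks are 1,4-addition, and Ferrier-type ionisation of the tertiary allylic ester 22 (a 2,3-unsaturated pyranoside) during acylation or handling.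

**Further compounds**
F1 | step 14 | (2S,3R)-6-hydroxy-2-[(3Z)-5-(TBSO)-3-methylpent-3-en-1-yl]-3-methyloxan-3-yl (5Z)-7-(TBSO)-2-diazo-6-methylhept-5-enoate (lactol, anomeric mixture) | OC1CC[C@@](C)(OC(=O)C(=[N+]=[N-])CC/C=C(/C)CO[Si](C)(C)C(C)(C)C)[C@H](CC/C(C)=C\CO[Si](C)(C)C(C)(C)C)O1
F2 | step 14 | (4R,5S,8Z)-10-(TBSO)-1,5-dihydroxy-4,8-dimethyldec-8-en-4-yl (5Z)-7-(TBSO)-2-diazo-6-methylhept-5-enoate | OCCC[C@@](C)(OC(=O)C(=[N+]=[N-])CC/C=C(/C)CO[Si](C)(C)C(C)(C)C)[C@@H](O)CC/C(C)=C\CO[Si](C)(C)C(C)(C)C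
F3 | step 14 | (5S,6R)-6-(3-hydroxypropyl)-6-methyl-3-[(3Z)-5-(TBSO)-4-methylpent-3-en-1-yl]-5-[(3Z)-5-(TBSO)-3-methylpent-3-en-1-yl]-1,4-dioxan-2-one (C3 epimers) | OCCC[C@@]1(C)OC(=O)C(CC/C=C(/C)CO[Si](C)(C)C(C)(C)C)O[C@H]1CC/C(C)=C\CO[Si](C)(C)C(C)(C)C
F4 | step 14 | 3-{(2R,3S)-2-methyl-5-[(3Z)-5-(TBSO)-4-methylpent-3-en-1-yl]-3-[(3Z)-5-(TBSO)-3-methylpent-3-en-1-yl]-6-oxo-1,4-dioxan-2-yl}propanal (C5 epimers) | O=CCC[C@@]1(C)OC(=O)C(CC/C=C(/C)CO[Si](C)(C)C(C)(C)C)O[C@H]1CC/C(C)=C\CO[Si](C)(C)C(C)(C)C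
F5 | step 14 | (1R,2S,5R,9S)-2-hydroxy-1-[(3Z)-5-(TBSO)-4-methylpent-3-en-1-yl]-9-[(3Z)-5-(TBSO)-3-methylpent-3-en-1-yl]-5-methyl-6,8-dioxabicyclo[3.2.2]nonan-7-one | C/C(=C/CC[C@@]12O[C@@H](CC/C(C)=C\CO[Si](C)(C)C(C)(C)C)[C@@](C)(CC[C@@H]1O)OC2=O)CO[Si](C)(C)C(C)(C)C
F6 | step 13 | (2S,3R,6S)-6-(TBSO)-2-[(3Z)-5-(TBSO)-3-methylpent-3-en-1-yl]-3-methyloxan-3-yl (5Z)-2-azido-7-(TBSO)-6-methylhept-5-enoate (α-epimers) | CC(C)(C)[Si](C)(C)O[C@H]1CC[C@@](C)(OC(=O)C(N=[N+]=[N-])CC/C=C(/C)CO[Si](C)(C)C(C)(C)C)[C@H](CC/C(C)=C\CO[Si](C)(C)C(C)(C)C)O1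
F7 | step 13 | (2S,3R,6S)-6-(TBSO)-2-[(3Z)-5-(TBSO)-3-methylpent-3-en-1-yl]-3-methyloxan-3-yl (5Z)-2-amino-7-(TBSO)-6-methylhept-5-enoate (α-epimers) | CC(C)(C)[Si](C)(C)O[C@H]1CC[C@@](C)(OC(=O)C(N)CC/C=C(/C)CO[Si](C)(C)C(C)(C)C)[C@H](CC/C(C)=C\CO[Si](C)(C)C(C)(C)C)O1
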